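Readings and results stem from a simulated flask for an exercise, noise included.

This flask cannot use up its D: each D that reacts takes one L, and the L charged is only 90.0% of the D charged. By the proposed steps each X takes a second L, so D gone plus X made can reach at most the L budget, L charged over D charged. That makes L the limiting reagent.

common to all: D 0.62 M
- elm: L 0.84 M; run made earlier
- flask: L 0.558 M; time 15 d

elm run (percent of the D charged)

| time / d | X / % | E / % | D / % |
|---|---|---|---|
| 0.417 | 3.1 | 1.1 | 47.1 |
| 1.04 | 9.3 | 4.1 | 23.8 |
| 2.00 | 14.6 | 9.7 | 11.5 |
| 3.00 | 17.0 | 16.4 | 7.4 |
| 5.00 | 19.6 | 27.8 | 3.7 |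

(scatter of a reading: 0.3 percentage points)

- for X the G are counted in
- as a solid, counted per litre of solution: G
- the analysis behind the earlier runs scatters by 0.3 percentage points, standard deviation
- steps that have been proposed: D + L -> Z; Z -> J; Z -> Q; L + Q -> X; J -> E; G <-> X

* ratio of X to E at 12 h
* ratio of X to E at 15 d
* which of X and E there is more of at 15 d

How much X comes before the budget is spent? My readings come from the elm run, whose budget is 135%, and I doubt that so different a charge can speak for this flask. By the proposed steps, both steps that spend L run in proportion to L, but Z goes on to J and Q without L, so L drops out of the X gained per D gone only approximately, and only if Z is short-lived. I assume that it is. This flask should then roughly walk the elm curve of X against D gone and stop sooner. In elm, D gone plus X is 85.5% at 1.04 d and 103% at 2.00 d, so the stop lies between them. A straight line between the two readings puts X at 10.7% and D gone at 79.3%. A reading scatters by 0.3 percentage points, and the line and the assumption add their own error, so I take that X as a rough estimate.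

That gives X, but the question is a ratio. J to E takes no L, so E can go on after X stops, and elm already shows E at 27.8% at 5.00 d, above my stop. I expect E ahead at 15 d. For 12 h I take the first elm ratio, a rough 2.82.

The forecast says 2 at 12 h, 0.24 at 15 d and E ahead, expecting that “L runs out within about a week”.

The flask gives 2.69 at 12 h and 0.229 at 15 d, with E at 48.5% of the D charged and X at 11.1%, against my 10.7%. L then stands at 0.0118% of its own charge. D gone plus X comes to 90.0%, against the budget of 90.0%.

    D + L → Z (k = 0.119 L mol⁻¹ h⁻¹)
    Z → J (k = 0.273 h⁻¹)
    Z → Q (k = 0.0773 h⁻¹)
    L + Q → X (k = 0.155 L mol⁻¹ h⁻¹)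
    J → E (k = 0.00466 h⁻¹)
    G ⇌ X, rate k6*(cs6 - [X]) while solid is left; crystals form when [X] > cs6 (solubility = 0.320 M, k = 0.712 h⁻¹)

The neighbour flask with 0.33 M of L has a budget of 53.2%, just short of the 56.0% spent at the first elm reading. Scaling that X back gives me 2.95% and D gone 50.3%. The computed neighbour has X at 3.65% and D gone 49.6%.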